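**Retrosynthetic overview**
1. Maackiaflavanone A comes from the bis-MOM ether of the (2S)-flavanone by mild acid methanolysis. The C2–C1' bond and the only stereocenter come from a rhodium-catalysed asymmetric 1,4-addition of a ring B boronic acid to 5-O-MOM-7-methoxy-8-prenylchromone.
2. The chromone: ring C is closed on the symmetric 2',6'-dihydroxy-4'-methoxyacetophenone (enaminone route), and the prenyl group is brought to C8 by 5-O-prenylation and an Eu(fod)3 para-Claisen–Cope rearrangement.
3. Ring B fragment: the 2,2-dimethylpyran ring is cut at both of its bonds to ring B (C5'–CH= and C4'–O). This gives an arene with I at C5', Br at C4', OMOM at C2' and Cl at C1' (latent boron), and the four-atom unit O–CMe2–CH=CH held as a five-membered oxaborole.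
4. Enabling feature: the pyran ring is fused to ring B through two adjacent aromatic carbons of unlike kind (C4' oxygen-bearing, C5' carbon-bearing), and its other four atoms form a Z-configured C,O-dinucleophile whose tertiary alkoxide has no beta-hydrogen. The I/Br pair fixes the regiochemistry and the temporary B–O ring fixes the Z geometry.
5. Ring order: oxaborole (temporary ring) → dimethylpyran ring on ring B (key step); separately, pyranone ring C on ring A; then union of the two halves at C2.

Key step: step 5

Assumption: the face selectivity of the rhodium/(S)-biaryl bisphosphine catalyst on the chromone is taken to follow that established for 2-cyclohexenone, which corresponds to the 2S product; if a model reaction shows the opposite sense, the (R)-ligand is used with no other change.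

Step 1
Reactants: 1 ethyl (2Z)-3-iodoprop-2-enoate
Product: 2 (3Z)-4-iodo-2-methylbut-3-en-2-ol
Conditions: MeMgBr (2.5 equiv), Et2O, −78 °C to −20 °C; aq. NH4Cl
Reagents that add atoms: methylmagnesium bromide, C[Mg]Br
Why: twofold 1,2-addition of a Grignard reagent to the ester at low temperature should give the tertiary alcohol without touching the Z-iodoalkene, whose geometry is carried over from 1.

Step 2
Reactants: 2 (3Z)-4-iodo-2-methylbut-3-en-2-ol
Product: 4 5,5-dimethyl-1,2-oxaborol-2(5H)-ol, via dilithio species 3 (not isolated)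
Conditions: t-BuLi (3.1 equiv), Et2O, −78 °C; B(Oi-Pr)3, −78 °C to rt; 1 M HCl
Reagents that add atoms: triisopropyl borate, CC(C)OB(OC(C)C)OC(C)C; water, O
Why: O–H deprotonation and iodine–lithium exchange with retention of alkene geometry give the chelated Z-vinyllithium alkoxide 3, whose borylation and acidic hydrolysis close the five-membered boronic hemiester, a ring that only the Z isomer can form.

Step 3
Reactants: 5 5-bromo-2-chlorophenol
Product: 6 5-bromo-2-chloro-4-iodophenol
Conditions: NIS (1.05 equiv), TsOH·H2O (10 mol%), MeCN, 0 °C to rt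
Reagents that add atoms: N-iodosuccinimide, O=C1CCC(=O)N1I
Why: electrophilic aromatic iodination is directed para to the free hydroxyl group, the ortho position between OH and Br being the more hindered one.

Step 4
Reactants: 6 5-bromo-2-chloro-4-iodophenol
Product: 7 1-bromo-4-chloro-2-iodo-5-(methoxymethoxy)benzene
Conditions: MOMCl, i-Pr2NEt, CH2Cl2, 0 °C to rt
Reagents that add atoms: chloromethyl methyl ether, COCCl
Why: O-alkylation of the phenol (MOM protection) masks the acidic hydroxyl for the palladium and rhodium steps and survives carbonate base and heat.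

Step 5
Reactants: 7 1-bromo-4-chloro-2-iodo-5-(methoxymethoxy)benzene; 4 5,5-dimethyl-1,2-oxaborol-2(5H)-ol
Product: 9 6-chloro-7-(methoxymethoxy)-2,2-dimethyl-2H-chromene, via Z-alkenol 8 (not isolated)
Conditions: Pd(OAc)2 (5 mol%), dppf (6 mol%), 4 (1.05 equiv), Cs2CO3 (3 equiv), toluene/H2O (20:1), 60 °C, then 100 °C
Reagents that add atoms: none
Why: Proposed new method: one palladium/dppf catalyst is meant to run two cycles in one flask: oxidative addition into the C–I bond of 7 (well ahead of C–Br and C–Cl), transmetalation of the alkenyl carbon of oxaborole 4 and reductive elimination give Z-alkenol 8 with the geometry held by the boron–oxygen ring, hydrolysis of the borate ester frees the tertiary alkoxide, and a second oxidative addition into the neighbouring C–Br bond is followed by alkoxide binding and C–O reductive elimination from a seven-membered oxapalladacycle. The closest known reaction types are the Suzuki–Miyaura coupling of cyclic alkenylboronic hemiesters with aryl iodides, the palladium/dppf-catalysed intramolecular etherification of 2-bromoaryl-substituted tertiary alcohols to 2,2-dimethylchromans (Buchwald–Hartwig type) and domino Suzuki/C–heteroatom annulations of 1,2-dihaloarenes with 2-amino- or 2-hydroxyarylboron reagents; what is new is their merger with an alkenylboron partner that carries an aliphatic tertiary alkoxide. The pyran ring closes in the second cycle by intramolecular C(aryl)–O reductive elimination (formally a 6-exo attack of the alkoxide on the bromide-bearing carbon), and no stereocenter is formed. The step needs site selectivity (carbon to the former C–I carbon, oxygen to the former C–Br carbon, C–Cl left for step 6), which the I > Br > Cl order of oxidative addition and a bidentate ligand that does not activate aryl chlorides secure. It needs the Z alkene, which the temporary oxaborole ring secures, and freedom from beta-hydride elimination at the palladium alkoxide, which the fully substituted carbinol carbon secures; only a slight excess of 4 is used so that a second C–C coupling at C–Br does not compete with the intramolecular etherification.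

Step 6
Reactants: 9 6-chloro-7-(methoxymethoxy)-2,2-dimethyl-2H-chromene
Product: 10 2-[7-(methoxymethoxy)-2,2-dimethyl-2H-chromen-6-yl]-4,4,5,5-tetramethyl-1,3,2-dioxaborolane
Conditions: Pd2(dba)3 (2 mol%), XPhos (8 mol%), B2pin2 (1.5 equiv), KOAc (3 equiv), 1,4-dioxane, 100 °C
Reagents that add atoms: bis(pinacolato)diboron, CC1(C)OB(OC1(C)C)B1OC(C)(C)C(C)(C)O1
Why: Miyaura borylation, in which the dialkylbiarylphosphine ligand enables oxidative addition into the electron-rich aryl chloride while the chromene olefin and the MOM ether stay inert.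

Step 7
Reactants: 10 2-[7-(methoxymethoxy)-2,2-dimethyl-2H-chromen-6-yl]-4,4,5,5-tetramethyl-1,3,2-dioxaborolane
Product: 11 [7-(methoxymethoxy)-2,2-dimethyl-2H-chromen-6-yl]boronic acid
Conditions: NaIO4 (3 equiv), NH4OAc (3 equiv), acetone/H2O (1:1), rt
Reagents that add atoms: water, O
Why: oxidative cleavage of the liberated pinacol by periodate drives the hydrolysis of the pinacol boronate to the free boronic acid, the form that transmetalates to rhodium without added base.

Step 8
Reactants: 12 1-(2,6-dihydroxy-4-methoxyphenyl)ethan-1-one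
Product: 14 5-hydroxy-7-methoxy-4H-chromen-4-one, via enaminone 13 (not isolated)
Conditions: Me2NCH(OMe)2 (2.2 equiv), toluene, 90 °C; then conc. HCl, CH2Cl2, 40 °C
Reagents that add atoms: N,N-dimethylformamide dimethyl acetal, COC(OC)N(C)C
Why: condensation of the methyl ketone with the formamide acetal gives enaminone 13, and acid-promoted 6-endo addition–elimination by an ortho-hydroxyl closes the pyranone ring (enaminone route to chromones); the two hydroxyls of 12 are equivalent, so no regiochemical question arises.

Step 9
Reactants: 14 5-hydroxy-7-methoxy-4H-chromen-4-one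
Product: 15 7-methoxy-5-[(3-methylbut-2-en-1-yl)oxy]-4H-chromen-4-one
Conditions: prenyl bromide (1.5 equiv), K2CO3, DMF, 60 °C
Reagents that add atoms: 1-bromo-3-methylbut-2-ene, CC(C)=CCBr
Why: Williamson O-alkylation of the chelated 5-hydroxyl with the allylic bromide under carbonate in a dipolar aprotic solvent.

Step 10
Reactants: 15 7-methoxy-5-[(3-methylbut-2-en-1-yl)oxy]-4H-chromen-4-one
Product: 18 5-hydroxy-7-methoxy-8-(3-methylbut-2-en-1-yl)-4H-chromen-4-one, via ortho-dienone 16 (not isolated), via para-dienone 17 (not isolated)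
Conditions: Eu(fod)3 (10 mol%), CHCl3, 60 °C, sealed tube
Reagents that add atoms: none
Why: Lewis-acid-catalysed para-Claisen–Cope rearrangement: the aromatic Claisen shift can only go to C6 (C4a is blocked), the 1,1-dimethylallyl dienone 16 undergoes a Cope shift to C8, and tautomerization of 17 restores ring A with the prenyl group at C8.

Step 11
Reactants: 18 5-hydroxy-7-methoxy-8-(3-methylbut-2-en-1-yl)-4H-chromen-4-one
Product: 19 7-methoxy-5-(methoxymethoxy)-8-(3-methylbut-2-en-1-yl)-4H-chromen-4-one
Conditions: MOMCl (3 equiv), i-Pr2NEt (4 equiv), DMAP (10 mol%), CH2Cl2, 40 °C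
Reagents that add atoms: chloromethyl methyl ether, COCCl
Why: MOM protection of the chelated 5-hydroxyl, which could otherwise bind rhodium as a beta-ketophenolate chelate and slow the next step.

Step 12
Reactants: 19 7-methoxy-5-(methoxymethoxy)-8-(3-methylbut-2-en-1-yl)-4H-chromen-4-one; 11 [7-(methoxymethoxy)-2,2-dimethyl-2H-chromen-6-yl]boronic acid
Product: 20 (2S)-7-methoxy-5-(methoxymethoxy)-2-[7-(methoxymethoxy)-2,2-dimethyl-2H-chromen-6-yl]-8-(3-methylbut-2-en-1-yl)-2,3-dihydro-4H-chromen-4-one
Conditions: [RhCl(C2H4)2]2 (1.5 mol%), (S)-MeO-F12-BIPHEP (3.3 mol%), aq. KOH (6 mol%, forms the hydroxorhodium complex), 11 (2.5 equiv), toluene/H2O (10:1), 30 °C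
Reagents that add atoms: none
Why: rhodium-catalysed asymmetric 1,4-addition of an arylboronic acid to a chromone (Hayashi–Miyaura reaction), in which aryl transfer from boron to rhodium, enantioface-selective insertion of the chromone C2=C3 bond and hydrolysis of the rhodium enolate set the C2 stereocenter under control of the chiral bisphosphine, while the essentially base-free medium should keep ring C from reopening.

Step 13
Reactants: 20 (2S)-7-methoxy-5-(methoxymethoxy)-2-[7-(methoxymethoxy)-2,2-dimethyl-2H-chromen-6-yl]-8-(3-methylbut-2-en-1-yl)-2,3-dihydro-4H-chromen-4-one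
Product: 21 maackiaflavanone A
Conditions: HCl (2 M in MeOH), THF, 0 °C to rt
Reagents that add atoms: none
Why: acid-catalysed acetal exchange with methanol removes both MOM ethers under conditions that should be mild enough to leave the chromene, the prenyl group (no free ortho-hydroxyl to cyclize onto) and the C2 stereocenter untouched.

**Compound list**
1 | ethyl (2Z)-3-iodoprop-2-enoate | CCOC(=O)/C=C\I | starting material
2 | (3Z)-4-iodo-2-methylbut-3-en-2-ol | CC(C)(O)/C=C\I | intermediate
3 | lithium (3Z)-4-lithio-2-methylbut-3-en-2-olate (dilithio species) | [Li]/C=C\C(C)(C)O[Li] | intermediate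
4 | 5,5-dimethyl-1,2-oxaborol-2(5H)-ol | CC1(C)C=CB(O)O1 | intermediate
5 | 5-bromo-2-chlorophenol | Oc1cc(Br)ccc1Cl | starting material
6 | 5-bromo-2-chloro-4-iodophenol | Oc1cc(Br)c(I)cc1Cl | intermediate
7 | 1-bromo-4-chloro-2-iodo-5-(methoxymethoxy)benzene | COCOc1cc(Br)c(I)cc1Cl | intermediate
8 | (3Z)-4-[2-bromo-5-chloro-4-(methoxymethoxy)phenyl]-2-methylbut-3-en-2-ol (Z-alkenol) | COCOc1cc(Br)c(/C=C\C(C)(C)O)cc1Cl | intermediate
9 | 6-chloro-7-(methoxymethoxy)-2,2-dimethyl-2H-chromene | COCOc1cc2OC(C)(C)C=Cc2cc1Cl | intermediate
10 | 2-[7-(methoxymethoxy)-2,2-dimethyl-2H-chromen-6-yl]-4,4,5,5-tetramethyl-1,3,2-dioxaborolane | COCOc1cc2OC(C)(C)C=Cc2cc1B1OC(C)(C)C(C)(C)O1 | intermediate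
11 | [7-(methoxymethoxy)-2,2-dimethyl-2H-chromen-6-yl]boronic acid | COCOc1cc2OC(C)(C)C=Cc2cc1B(O)O | intermediate
12 | 1-(2,6-dihydroxy-4-methoxyphenyl)ethan-1-one | CC(=O)c1c(O)cc(OC)cc1O | starting material
13 | (2E)-1-(2,6-dihydroxy-4-methoxyphenyl)-3-(dimethylamino)prop-2-en-1-one (enaminone) | CN(C)/C=C/C(=O)c1c(O)cc(OC)cc1O | intermediate
14 | 5-hydroxy-7-methoxy-4H-chromen-4-one | COc1cc(O)c2c(c1)occc2=O | intermediate
15 | 7-methoxy-5-[(3-methylbut-2-en-1-yl)oxy]-4H-chromen-4-one | COc1cc(OCC=C(C)C)c2c(c1)occc2=O | intermediate
16 | 7-methoxy-6-(2-methylbut-3-en-2-yl)-4H-chromene-4,5(6H)-dione (ortho-dienone) | C=CC(C)(C)C1C(=O)C2=C(OC=CC2=O)C=C1OC | intermediate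
17 | 7-methoxy-8-(3-methylbut-2-en-1-yl)-4H-chromene-4,5(8H)-dione (para-dienone) | CC(C)=CCC1C(OC)=CC(=O)C2=C1OC=CC2=O | intermediate
18 | 5-hydroxy-7-methoxy-8-(3-methylbut-2-en-1-yl)-4H-chromen-4-one | COc1cc(O)c2c(c1CC=C(C)C)occc2=O | intermediate
19 | 7-methoxy-5-(methoxymethoxy)-8-(3-methylbut-2-en-1-yl)-4H-chromen-4-one | COc1cc(OCOC)c2c(c1CC=C(C)C)occc2=O | intermediate
20 | (2S)-7-methoxy-5-(methoxymethoxy)-2-[7-(methoxymethoxy)-2,2-dimethyl-2H-chromen-6-yl]-8-(3-methylbut-2-en-1-yl)-2,3-dihydro-4H-chromen-4-one | COc1cc(OCOC)c2c(c1CC=C(C)C)O[C@H](c1cc3c(cc1OCOC)OC(C)(C)C=C3)CC2=O | intermediate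
21 | maackiaflavanone A, (2S)-5-hydroxy-2-(7-hydroxy-2,2-dimethyl-2H-chromen-6-yl)-7-methoxy-8-(3-methylbut-2-en-1-yl)-2,3-dihydro-4H-chromen-4-one | COc1cc(O)c2c(c1CC=C(C)C)O[C@H](c1cc3c(cc1O)OC(C)(C)C=C3)CC2=O | target

**Step count and risks**
Total step count: 13. Longest linear sequence: 7 steps (steps 3, 4, 5, 6, 7, 12, 13 from 5; equally steps 1, 2, 5, 6, 7, 12, 13 from 1).

Steps most likely to fail:

1. Step 5 (proposed new method). The second catalytic cycle may stall, because oxidative addition into the hindered C–Br bond or the C–O reductive elimination is slow. The open Z-alkenol would then isomerize to the E alkene or take up a second alkenyl group at C–Br. The fallback uses known chemistry, sets out from 7 and comes back at 9, and makes the two bonds one at a time through an alkyne. Sonogashira coupling of 7 with 2-methylbut-3-yn-2-ol at the C–I bond (PdCl2(PPh3)2, CuI, Et3N, rt) should give 4-[2-bromo-5-chloro-4-(methoxymethoxy)phenyl]-2-methylbut-3-yn-2-ol F1. Z-selective semi-hydrogenation (H2, Pd/CaCO3 poisoned with Pb(OAc)2, quinoline, EtOAc) should give 8, now isolated. A separate palladium-catalysed intramolecular etherification of the tertiary alcohol (Pd(OAc)2, dppf, NaOt-Bu, toluene, 90 °C) should then close the pyran ring to 9.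

2. Step 12. Aryl transfer and insertion may be slow with the ortho-substituted, electron-rich aryl group, so that protodeboronation wins, or the facial selectivity on the 5,7,8-trisubstituted chromone may be insufficient. The fallback sets out from 19 and 11 and comes back at 20, and separates bond formation from stereocontrol. Addition with a more forcing achiral catalyst ([Rh(OH)(cod)]2, 1,4-dioxane/H2O, 60 °C) should give the racemic flavanone F2. Kinetic resolution by asymmetric transfer hydrogenation (RuCl(p-cymene)(TsDPEN), the catalyst antipode that reduces the 2R ketone faster, HCO2H/Et3N, stopped near half conversion) should convert the 2R enantiomer into (2R,4R)-7-methoxy-5-(methoxymethoxy)-2-[7-(methoxymethoxy)-2,2-dimethyl-2H-chromen-6-yl]-8-(3-methylbut-2-en-1-yl)-3,4-dihydro-2H-chromen-4-ol F3, which is removed by chromatography, and leave (2S)-20.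

3. Step 10. The ortho-dienone may tautomerize before the Cope shift, which would leave the 1,1-dimethylallyl group at C6 (and allow its cyclization onto the 5-hydroxyl) instead of delivering a prenyl group to C8. The fallback sets out from 14 and comes back at 19, and installs the prenyl group by cross-coupling. MOM protection of 14 (MOMCl, i-Pr2NEt, CH2Cl2) should give 7-methoxy-5-(methoxymethoxy)-4H-chromen-4-one F4. Electrophilic iodination at C8 (I2, CF3CO2Ag, CH2Cl2, 0 °C) should give 8-iodo-7-methoxy-5-(methoxymethoxy)-4H-chromen-4-one F5. Stille coupling with tributyl(3-methylbut-2-en-1-yl)stannane (Pd(PPh3)4, DMF, 90 °C) should give 19.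

**Further compounds**
F1 | step 5 | 4-[2-bromo-5-chloro-4-(methoxymethoxy)phenyl]-2-methylbut-3-yn-2-ol | COCOc1cc(Br)c(C#CC(C)(C)O)cc1Cl
F2 | step 12 | racemic 7-methoxy-5-(methoxymethoxy)-2-[7-(methoxymethoxy)-2,2-dimethyl-2H-chromen-6-yl]-8-(3-methylbut-2-en-1-yl)-2,3-dihydro-4H-chromen-4-one | COc1cc(OCOC)c2c(c1CC=C(C)C)OC(c1cc3c(cc1OCOC)OC(C)(C)C=C3)CC2=O
F3 | step 12 | (2R,4R)-7-methoxy-5-(methoxymethoxy)-2-[7-(methoxymethoxy)-2,2-dimethyl-2H-chromen-6-yl]-8-(3-methylbut-2-en-1-yl)-3,4-dihydro-2H-chromen-4-ol | COc1cc(OCOC)c2c(c1CC=C(C)C)O[C@@H](c1cc3c(cc1OCOC)OC(C)(C)C=C3)C[C@H]2O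
F4 | step 10 | 7-methoxy-5-(methoxymethoxy)-4H-chromen-4-one | COc1cc(OCOC)c2c(c1)occc2=O
F5 | step 10 | 8-iodo-7-methoxy-5-(methoxymethoxy)-4H-chromen-4-one | COc1cc(OCOC)c2c(c1I)occc2=O
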